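Locants (daucane numbering): C1 = quaternary C–CH3; C2, C3 = CH2 of ring A (five-membered); C4 = C(OH)(i-Pr); C5 = ring-fusion CH; C6 = CH–O-aroyl; C7 = CH2; C8 = C(CH3)=; C9 = CH=; C10 = CH–O-tigloyl; ring B = seven-membered ring.
Cuts: the two ester C–O bonds; C8=C9 (ring B, metathesis); C4–OH and C4–i-Pr (back to a C4 ketone through the C3=C4 alkene); C3–C4 (ring A); C5–C6 (aldol) and C1–C2 (conjugate addition) on a butenolide.
Enabling feature: C4 is 1,3 to the quaternary C1 through C5, and C1 carries the two-carbon arm C2–C3. With C4 as a formyl carbon and C2=C3 as a vinyl group the five atoms of ring A are a 4-pentenal, so rhodium-catalysed hydroacylation closes C3–C4 and leaves the C4 ketone needed for i-Pr and OH.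
Forward: the lactone O10–C10–C1–C5–C4 is a temporary ring on which C1, C5 and C6 are set; it is opened to the aldehyde, ring A is closed (C3–C4), C4 is elaborated, ring B is closed last (C8=C9), then the two esters are attached.
Stereochemistry: C10 from a catalytic asymmetric alkynylation; C1, C5 and C6 relayed from C10 on the lactone (anti conjugate addition, anti aldol); C4 from epoxidation of C3=C4 on the face trans to the C6 arm, then hydride opening at C3.

Key step: step 9

Remark: the sense of induction of the ProPhenol catalyst in step 1 is taken from related enals; the ligand antipode that gives the 4R alcohol is the one used.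

Step 1
Reactants: 1 (2E)-but-2-enal; 2 methyl propiolate
Product: 3 methyl (4R,5E)-4-hydroxyhept-5-en-2-ynoate
Conditions: Me2Zn, ProPhenol ligand (10 mol%), Ph3PO (20 mol%), toluene, 4 °C
Reagents that add atoms: none
Why: Dinuclear zinc ProPhenol-catalysed enantioselective 1,2-addition of the zinc acetylide of 2 to the enal (Trost asymmetric alkynylation) should set C10 as the R carbinol by catalyst control of the aldehyde face.

Step 2
Reactants: 3 methyl (4R,5E)-4-hydroxyhept-5-en-2-ynoate
Product: 4 (5R)-4-methyl-5-[(1E)-prop-1-en-1-yl]furan-2(5H)-one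
Conditions: Me2CuLi (from MeLi and CuI), THF, −78 °C; aq. NH4Cl, then rt
Reagents that add atoms: lithium dimethylcuprate, [Li+].C[Cu-]C
Why: syn-Carbocupration of the ynoate puts CH3 on C1 and leaves the ester cis to the C10 carbinol, so the Z hydroxy enoate should lactonise on work-up (cuprate conjugate addition–lactonisation); C10 is not touched.

Step 3
Reactants: 5 3-methylbut-3-en-1-ol
Product: 6 3-methylbut-3-enal
Conditions: Dess–Martin periodinane, CH2Cl2, 0 °C to rt; used at once as a solution
Reagents that add atoms: none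
Why: Dess–Martin oxidation of the primary homoallylic alcohol under neutral conditions should avoid migration of the double bond into conjugation.

Step 4
Reactants: 4 (5R)-4-methyl-5-[(1E)-prop-1-en-1-yl]furan-2(5H)-one; 6 3-methylbut-3-enal
Product: 8 aldol lactone (3S,4S,5R)-4-ethenyl-3-[(1S)-1-hydroxy-3-methylbut-3-en-1-yl]-4-methyl-5-[(1E)-prop-1-en-1-yl]oxolan-2-one, via silyl ketene acetal 7 (not isolated)
Conditions: CH2=CHMgBr, CuI (20 mol%), TMSCl, THF, −78 to −30 °C; pentane, filtration; then 6, BF3·OEt2, CH2Cl2, −78 °C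
Reagents that add atoms: vinylmagnesium bromide, C=C[Mg]Br; chlorotrimethylsilane, C[Si](C)(C)Cl (silyl group present in 7 only)
Why: TMSCl-accelerated copper-catalysed conjugate addition of the vinyl Grignard reagent anti to the C10 propenyl group should create the quaternary C1 (S) and give 7, whose Mukaiyama aldol addition to 6 through an open transition state on the C5 face away from the C10 substituent should give the anti aldol (C5 S, C6 S); THF and low temperature are chosen to keep the copper reagent from displacing the allylic lactone C–O bond.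

Step 5
Reactants: 8 aldol lactone
Product: 9 tert-butyldimethylsilyl ether of 8 at the C6 oxygen
Conditions: TBSOTf, 2,6-lutidine, CH2Cl2, −78 to 0 °C
Reagents that add atoms: tert-butyldimethylsilyl triflate, CC(C)(C)[Si](C)(C)OS(=O)(=O)C(F)(F)F
Why: Silylation of the secondary aldol hydroxyl with a silyl triflate and a hindered base (silyl ether formation) also blocks retro-aldol cleavage in the later steps.

Step 6
Reactants: 9 silyl-protected aldol lactone
Product: 10 γ-hydroxy Weinreb amide (C4 amide, C10–OH free)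
Conditions: MeNH(OMe)·HCl, i-PrMgCl, THF, −20 to 0 °C
Reagents that add atoms: N,O-dimethylhydroxylamine hydrochloride, CNOC.Cl
Why: Aminolysis of the lactone by the chloromagnesium amide (Weinreb amide formation) should open the temporary ring at the C4–O10 bond and free the C10 hydroxyl without touching a stereocentre.

Step 7
Reactants: 10 γ-hydroxy Weinreb amide
Product: 11 Weinreb amide with C10–O-triethylsilyl
Conditions: TESOTf, 2,6-lutidine, CH2Cl2, −78 °C
Reagents that add atoms: triethylsilyl triflate, CC[Si](CC)(CC)OS(=O)(=O)C(F)(F)F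
Why: Silylation of the secondary allylic C10 hydroxyl (silyl ether formation) prevents re-lactonisation and later lactol formation, and the triethylsilyl ether stays distinguishable from the TBS ether at C6.

Step 8
Reactants: 11 silylated Weinreb amide
Product: 12 4-pentenal (C4 formyl, C2=C3 vinyl on C1)
Conditions: i-Bu2AlH, THF, −78 °C; aq. potassium sodium tartrate
Reagents that add atoms: none
Why: Reduction of the Weinreb amide stops at the aldehyde through the chelated tetrahedral intermediate (Weinreb amide reduction), and the low temperature should keep the α-stereocentre C5 intact.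

Step 9
Reactants: 12 4-pentenal
Product: 13 (2S,3S)-2-[(1S)-1-{[tert-butyl(dimethyl)silyl]oxy}-3-methylbut-3-en-1-yl]-3-methyl-3-{(1R,2E)-1-[(triethylsilyl)oxy]but-2-en-1-yl}cyclopentan-1-one
Conditions: [Rh(nbd)(dppe)]BF4 (5 mol%), H2 then Ar, CH2Cl2, rt
Reagents that add atoms: none
Why: Oxidative addition of the cationic monovalent rhodium complex into the formyl C–H bond of 12 gives an acyl rhodium hydride, which adds across the C2=C3 vinyl group (hydride to C2, rhodium to C3), and reductive elimination from the six-membered acyl alkyl rhodacycle (Rh, C4, C5, C1, C2, C3) forms the C3–C4 bond. The closest known reaction type is the rhodium diphosphine-catalysed intramolecular hydroacylation of 4-pentenals to cyclopentanones. Ring A closes in a formally 5-endo-trig sense with respect to the vinyl group, which is why the closure runs through a metallacycle and not through a radical or polar addition. No stereocentre is formed: C1, C5, C6 and C10 are carried in from 12, and the neutral conditions should not epimerise C5, which lies α to the formyl and then to the keto group. The step needs chemoselectivity for the vinyl group on C1 over the propenyl and methallyl groups and over decarbonylation; the 4-pentenal spacing (the other alkenes would need seven-membered rhodacycles), the quaternary C1 that presses aldehyde and vinyl group together, and the chelating dppe ligand should secure it. The C4 ketone that results is the handle for the isopropyl group and the tertiary hydroxyl.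

Step 10
Reactants: 13 cyclopentanone
Product: 14 C3=C4 enol triflate
Conditions: KN(SiMe3)2, THF, −78 °C; PhNTf2
Reagents that add atoms: N-phenylbis(trifluoromethanesulfonimide), O=S(=O)(N(c1ccccc1)S(=O)(=O)C(F)(F)F)C(F)(F)F
Why: Kinetic deprotonation with the bulky amide base should occur at the unhindered C3 methylene and not at the tertiary, flanked C5–H, and O-triflation of the enolate gives the C3=C4 enol triflate (regioselective enol triflate formation).

Step 11
Reactants: 14 enol triflate
Product: 15 4-isopropyl cyclopentene (C3=C4)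
Conditions: i-PrMgCl, Fe(acac)3 (5 mol%), THF/NMP, −30 °C
Reagents that add atoms: isopropylmagnesium chloride, CC(C)[Mg]Cl
Why: Iron-catalysed cross-coupling of the alkenyl triflate with the secondary alkyl Grignard reagent (Kumada-type coupling under Fürstner conditions) is fast at low temperature, tolerates silyl ethers and should avoid the isomerisation to n-propyl that palladium can cause.

Step 12
Reactants: 15 4-isopropyl cyclopentene
Product: 16 C3–C4 epoxide with the oxygen cis to H-5
Conditions: mCPBA (1.05 equiv), CH2Cl2, −20 °C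
Reagents that add atoms: 3-chloroperbenzoic acid, OOC(=O)c1cccc(Cl)c1
Why: Prilezhaev epoxidation should take place at the most electron-rich, trisubstituted C3=C4 bond in preference to the 1,1-disubstituted and the allylic-oxygenated disubstituted alkenes (the selectivity known from limonene) and on the ring face trans to the allylic C6 arm, which sets the C4–O bond as in the target.

Step 13
Reactants: 16 epoxide
Product: 18 diol (C4–OH and C10–OH free; C6–O-TBS), via triethylsilyl ether 17 (not isolated)
Conditions: LiEt3BH, THF, 0 °C to rt; then MeOH, PPTS, rt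
Reagents that add atoms: none
Why: The small, strongly nucleophilic hydride should open the trisubstituted epoxide by SN2 attack at the secondary carbon C3 and leave the tertiary C4–OH with the configuration fixed in step 12 (hydride opening of an epoxide), after which the buffered acidic methanol cleaves only the triethylsilyl ether (selective desilylation).

Step 14
Reactants: 18 diol
Product: 19 (3S,3aS,4S,8R,8aS)-4-{[tert-butyl(dimethyl)silyl]oxy}-6,8a-dimethyl-3-(propan-2-yl)-1,2,3,3a,4,5,8,8a-octahydroazulene-3,8-diol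
Conditions: second-generation Hoveyda–Grubbs catalyst (5 mol%), toluene, 80 °C
Reagents that add atoms: none
Why: Ring-closing metathesis between the propenyl group on C10 and the 1,1-disubstituted alkene at C8 should close ring B with the trisubstituted C8=C9 bond, driven by loss of propene; the free allylic C10 hydroxyl helps initiation and the two arms are trans on the cyclopentane, as the trans ring fusion requires.

Step 15
Reactants: 19 bicyclic diol; 20 tigloyl chloride
Product: 21 C10 tiglate (C6–O-TBS, C4–OH)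
Conditions: Et3N, DMAP (cat.), CH2Cl2, 0 °C to rt
Reagents that add atoms: none
Why: DMAP-catalysed acylation with the acid chloride should esterify the secondary allylic C10 hydroxyl while the tertiary C4 hydroxyl stays free (selective esterification); the E geometry of the acyl group is the stable one and is kept.

Step 16
Reactants: 21 C10 tiglate
Product: 22 C10 tiglate with free C6–OH
Conditions: HF·pyridine, THF/pyridine, 0 °C to rt
Reagents that add atoms: none
Why: Fluoride cleavage of the secondary TBS ether under mildly acidic, non-basic conditions (desilylation) should cause neither acyl migration nor ionisation of the allylic ester.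

Step 17
Reactants: 22 C6 alcohol; 23 4-(acetyloxy)benzoyl chloride
Product: 24 C6 4-(acetyloxy)benzoate
Conditions: pyridine, DMAP (cat.), CH2Cl2, rt
Reagents that add atoms: none
Why: DMAP-catalysed acylation of the secondary C6 hydroxyl with the aroyl chloride (esterification), the tertiary C4 hydroxyl again being unreactive; the phenol is carried as its acetate to prevent self-acylation.

Step 18
Reactants: 24 C6 4-(acetyloxy)benzoate
Product: 25 target
Conditions: NH3 (7 M in MeOH), THF, 0 °C
Reagents that add atoms: none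
Why: Ammonolysis should cleave the phenyl acetate much faster than the alkyl benzoate and the hindered tiglate (chemoselective deacetylation of an aryl ester) and release the phenol.

Compound list
1 | (2E)-but-2-enal (crotonaldehyde) | C/C=C/C=O | starting material
2 | methyl prop-2-ynoate (methyl propiolate) | C#CC(=O)OC | starting material
3 | methyl (4R,5E)-4-hydroxyhept-5-en-2-ynoate | COC(=O)C#C[C@H](O)/C=C/C | intermediate
4 | (5R)-4-methyl-5-[(1E)-prop-1-en-1-yl]furan-2(5H)-one | CC1=CC(=O)O[C@@H]1/C=C/C | intermediate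
5 | 3-methylbut-3-en-1-ol | C=C(C)CCO | starting material
6 | 3-methylbut-3-enal | C=C(C)CC=O | intermediate
7 | {[(4S,5R)-4-ethenyl-4-methyl-5-[(1E)-prop-1-en-1-yl]-4,5-dihydrofuran-2-yl]oxy}(trimethyl)silane | C=C[C@@]1(C)C=C(O[Si](C)(C)C)O[C@@H]1/C=C/C | intermediate
8 | (3S,4S,5R)-4-ethenyl-3-[(1S)-1-hydroxy-3-methylbut-3-en-1-yl]-4-methyl-5-[(1E)-prop-1-en-1-yl]oxolan-2-one | C=C(C)C[C@H](O)[C@H]1C(=O)O[C@H](/C=C/C)[C@@]1(C)C=C | intermediate
9 | (3S,4S,5R)-3-[(1S)-1-{[tert-butyl(dimethyl)silyl]oxy}-3-methylbut-3-en-1-yl]-4-ethenyl-4-methyl-5-[(1E)-prop-1-en-1-yl]oxolan-2-one | C=C(C)C[C@H](O[Si](C)(C)C(C)(C)C)[C@H]1C(=O)O[C@H](/C=C/C)[C@@]1(C)C=C | intermediate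
10 | (2S,3S,4R,5E)-2-[(1S)-1-{[tert-butyl(dimethyl)silyl]oxy}-3-methylbut-3-en-1-yl]-3-ethenyl-4-hydroxy-N-methoxy-N,3-dimethylhept-5-enamide | C=C(C)C[C@H](O[Si](C)(C)C(C)(C)C)[C@@H](C(=O)N(C)OC)[C@]([C@H](O)/C=C/C)(C)C=C | intermediate
11 | (2S,3S,4R,5E)-2-[(1S)-1-{[tert-butyl(dimethyl)silyl]oxy}-3-methylbut-3-en-1-yl]-3-ethenyl-N-methoxy-N,3-dimethyl-4-[(triethylsilyl)oxy]hept-5-enamide | C=C(C)C[C@H](O[Si](C)(C)C(C)(C)C)[C@@H](C(=O)N(C)OC)[C@]([C@H](O[Si](CC)(CC)CC)/C=C/C)(C)C=C | intermediate
12 | (2S,3S,4R,5E)-2-[(1S)-1-{[tert-butyl(dimethyl)silyl]oxy}-3-methylbut-3-en-1-yl]-3-ethenyl-3-methyl-4-[(triethylsilyl)oxy]hept-5-enal | C=C(C)C[C@H](O[Si](C)(C)C(C)(C)C)[C@@H](C=O)[C@]([C@H](O[Si](CC)(CC)CC)/C=C/C)(C)C=C | intermediate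
13 | (2S,3S)-2-[(1S)-1-{[tert-butyl(dimethyl)silyl]oxy}-3-methylbut-3-en-1-yl]-3-methyl-3-{(1R,2E)-1-[(triethylsilyl)oxy]but-2-en-1-yl}cyclopentan-1-one | C=C(C)C[C@H](O[Si](C)(C)C(C)(C)C)[C@H]1C(=O)CC[C@@]1([C@H](O[Si](CC)(CC)CC)/C=C/C)C | intermediate
14 | (4S,5S)-5-[(1S)-1-{[tert-butyl(dimethyl)silyl]oxy}-3-methylbut-3-en-1-yl]-4-methyl-4-{(1R,2E)-1-[(triethylsilyl)oxy]but-2-en-1-yl}cyclopent-1-en-1-yl trifluoromethanesulfonate | C=C(C)C[C@H](O[Si](C)(C)C(C)(C)C)[C@H]1C(OS(=O)(=O)C(F)(F)F)=CC[C@@]1([C@H](O[Si](CC)(CC)CC)/C=C/C)C | intermediate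
15 | tert-butyl(dimethyl){[(1S)-3-methyl-1-[(1S,5S)-5-methyl-2-(propan-2-yl)-5-{(1R,2E)-1-[(triethylsilyl)oxy]but-2-en-1-yl}cyclopent-2-en-1-yl]but-3-en-1-yl]oxy}silane | C=C(C)C[C@H](O[Si](C)(C)C(C)(C)C)[C@H]1C(C(C)C)=CC[C@@]1([C@H](O[Si](CC)(CC)CC)/C=C/C)C | intermediate
16 | tert-butyl(dimethyl){[(1S)-3-methyl-1-[(1S,2S,3S,5R)-3-methyl-1-(propan-2-yl)-3-{(1R,2E)-1-[(triethylsilyl)oxy]but-2-en-1-yl}-6-oxabicyclo[3.1.0]hexan-2-yl]but-3-en-1-yl]oxy}silane (epoxide oxygen cis to H-2 of the bicycle) | C=C(C)C[C@H](O[Si](C)(C)C(C)(C)C)[C@H]1[C@]2(C(C)C)O[C@@H]2C[C@@]1([C@H](O[Si](CC)(CC)CC)/C=C/C)C | intermediate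
17 | (1S,2S,3S)-2-[(1S)-1-{[tert-butyl(dimethyl)silyl]oxy}-3-methylbut-3-en-1-yl]-3-methyl-1-(propan-2-yl)-3-{(1R,2E)-1-[(triethylsilyl)oxy]but-2-en-1-yl}cyclopentan-1-ol | C=C(C)C[C@H](O[Si](C)(C)C(C)(C)C)[C@H]1[C@@](O)(C(C)C)CC[C@@]1([C@H](O[Si](CC)(CC)CC)/C=C/C)C | intermediate
18 | (1S,2S,3S)-2-[(1S)-1-{[tert-butyl(dimethyl)silyl]oxy}-3-methylbut-3-en-1-yl]-3-[(1R,2E)-1-hydroxybut-2-en-1-yl]-3-methyl-1-(propan-2-yl)cyclopentan-1-ol | C=C(C)C[C@H](O[Si](C)(C)C(C)(C)C)[C@H]1[C@@](O)(C(C)C)CC[C@@]1([C@H](O)/C=C/C)C | intermediate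
19 | (3S,3aS,4S,8R,8aS)-4-{[tert-butyl(dimethyl)silyl]oxy}-6,8a-dimethyl-3-(propan-2-yl)-1,2,3,3a,4,5,8,8a-octahydroazulene-3,8-diol | O[C@@H]1C=C(C)C[C@H](O[Si](C)(C)C(C)(C)C)[C@@H]2[C@]1(C)CC[C@]2(O)C(C)C | intermediate
20 | (2E)-2-methylbut-2-enoyl chloride (tigloyl chloride) | C/C=C(\C)C(Cl)=O | starting material
21 | (3S,3aS,4S,8R,8aS)-4-{[tert-butyl(dimethyl)silyl]oxy}-3-hydroxy-6,8a-dimethyl-3-(propan-2-yl)-1,2,3,3a,4,5,8,8a-octahydroazulen-8-yl (2E)-2-methylbut-2-enoate | C/C=C(\C)C(=O)O[C@@H]1C=C(C)C[C@H](O[Si](C)(C)C(C)(C)C)[C@@H]2[C@]1(C)CC[C@]2(O)C(C)C | intermediate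
22 | (3S,3aS,4S,8R,8aS)-3,4-dihydroxy-6,8a-dimethyl-3-(propan-2-yl)-1,2,3,3a,4,5,8,8a-octahydroazulen-8-yl (2E)-2-methylbut-2-enoate | C/C=C(\C)C(=O)O[C@@H]1C=C(C)C[C@H](O)[C@@H]2[C@]1(C)CC[C@]2(O)C(C)C | intermediate
23 | 4-(acetyloxy)benzoyl chloride | CC(=O)Oc1ccc(cc1)C(Cl)=O | starting material
24 | (3S,3aS,4S,8R,8aS)-3-hydroxy-6,8a-dimethyl-8-{[(2E)-2-methylbut-2-enoyl]oxy}-3-(propan-2-yl)-1,2,3,3a,4,5,8,8a-octahydroazulen-4-yl 4-(acetyloxy)benzoate | C/C=C(\C)C(=O)O[C@@H]1C=C(C)C[C@H](OC(=O)c2ccc(OC(C)=O)cc2)[C@@H]2[C@]1(C)CC[C@]2(O)C(C)C | intermediate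
25 | (3S,3aS,4S,8R,8aS)-3-hydroxy-6,8a-dimethyl-8-{[(2E)-2-methylbut-2-enoyl]oxy}-3-(propan-2-yl)-1,2,3,3a,4,5,8,8a-octahydroazulen-4-yl 4-hydroxybenzoate | C/C=C(\C)C(=O)O[C@@H]1C=C(C)C[C@H](OC(=O)c2ccc(O)cc2)[C@@H]2[C@]1(C)CC[C@]2(O)C(C)C | target

Total step count: 18. Longest linear sequence: 17 steps (steps 1, 2 and 4 to 18; step 3 prepares aldehyde 6 on a side branch).

Steps most likely to fail

Step 4. In the second stage the Lewis acid may move the double bond of 6 into conjugation, or the open transition state may give poor control of the C5 face and of the anti relationship. The fallback starts from 4: the conjugate addition is run alone (same copper-catalysed addition, quenched with aq. NH4Cl) to give the saturated lactone (4R,5R)-4-ethenyl-4-methyl-5-[(1E)-prop-1-en-1-yl]oxolan-2-one F1, which is purified. The C5–C6 bond is then made by a closed-transition-state aldol reaction of its dicyclohexylboron enolate (c-Hex2BOTf, Et3N, CH2Cl2, −78 °C, then 6), where the ring-enforced enolate geometry should give the anti aldol without Lewis acid or strong base. This returns to the route at 8.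

Step 12. Epoxidation of the unhindered 1,1-disubstituted alkene of the C6 arm may compete with the hindered C3=C4 bond, and the C10 arm on the upper face may erode the facial preference. The fallback starts from 15 and closes ring B first (second-generation Hoveyda–Grubbs catalyst, toluene, 80 °C) to give the bicyclic diene tert-butyl(dimethyl){[(3aS,4S,8R,8aS)-6,8a-dimethyl-3-(propan-2-yl)-8-[(triethylsilyl)oxy]-1,3a,4,5,8,8a-hexahydroazulen-4-yl]oxy}silane F2. In F2 the only other alkene, C8=C9, is shielded and deactivated by the allylic silyloxy group, and the angular methyl group blocks the lower face of ring A. Epoxidation with mCPBA should then give the 2,3-epoxide of F2 with the oxygen cis to H-3a F3, LiEt3BH opens it to (3S,3aS,4S,8R,8aS)-4-{[tert-butyl(dimethyl)silyl]oxy}-6,8a-dimethyl-3-(propan-2-yl)-8-[(triethylsilyl)oxy]-1,2,3,3a,4,5,8,8a-octahydroazulen-3-ol F4, and PPTS in MeOH removes the triethylsilyl group. This returns to the route at 19.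

Step 6. Attack of the magnesium amide at the hindered, α-branched lactone carbonyl may be slow, and the γ-hydroxy amide may close back to the lactone during work-up. The fallback starts from 9: LiAlH4 (THF, 0 °C) reduces the lactone to the diol (2R,3S,4R,5E)-2-[(1S)-1-{[tert-butyl(dimethyl)silyl]oxy}-3-methylbut-3-en-1-yl]-3-ethenyl-3-methylhept-5-ene-1,4-diol F5, and TESCl with imidazole gives the 1,4-bis-O-(triethylsilyl) ether of that diol F6. Swern oxidation (oxalyl chloride, DMSO, Et3N, CH2Cl2, −78 to −20 °C) oxidises a primary triethylsilyl ether directly to the aldehyde while secondary silyl ethers survive. This returns to the route at 12.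

Further compounds
F1 | step 4 | (4R,5R)-4-ethenyl-4-methyl-5-[(1E)-prop-1-en-1-yl]oxolan-2-one | C=C[C@@]1(C)CC(=O)O[C@@H]1/C=C/C
F2 | step 12 | tert-butyl(dimethyl){[(3aS,4S,8R,8aS)-6,8a-dimethyl-3-(propan-2-yl)-8-[(triethylsilyl)oxy]-1,3a,4,5,8,8a-hexahydroazulen-4-yl]oxy}silane | CC[Si](CC)(CC)O[C@@H]1C=C(C)C[C@H](O[Si](C)(C)C(C)(C)C)[C@@H]2[C@]1(C)CC=C2C(C)C
F3 | step 12 | 2,3-epoxide of F2, oxygen cis to H-3a | CC[Si](CC)(CC)O[C@@H]1C=C(C)C[C@H](O[Si](C)(C)C(C)(C)C)[C@@H]2[C@]1(C)C[C@H]3O[C@@]23C(C)C
F4 | step 12 | (3S,3aS,4S,8R,8aS)-4-{[tert-butyl(dimethyl)silyl]oxy}-6,8a-dimethyl-3-(propan-2-yl)-8-[(triethylsilyl)oxy]-1,2,3,3a,4,5,8,8a-octahydroazulen-3-ol | CC[Si](CC)(CC)O[C@@H]1C=C(C)C[C@H](O[Si](C)(C)C(C)(C)C)[C@@H]2[C@]1(C)CC[C@]2(O)C(C)C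
F5 | step 6 | (2R,3S,4R,5E)-2-[(1S)-1-{[tert-butyl(dimethyl)silyl]oxy}-3-methylbut-3-en-1-yl]-3-ethenyl-3-methylhept-5-ene-1,4-diol | C=C(C)C[C@H](O[Si](C)(C)C(C)(C)C)[C@@H](CO)[C@]([C@H](O)/C=C/C)(C)C=C
F6 | step 6 | 1,4-bis-O-(triethylsilyl) ether of diol F5 | C=C(C)C[C@H](O[Si](C)(C)C(C)(C)C)[C@@H](CO[Si](CC)(CC)CC)[C@]([C@H](O[Si](CC)(CC)CC)/C=C/C)(C)C=C
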